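The seven-membered ring is cut into a three-carbon unit (ring-fusion CH C5, carbinol carbon C6, methylene C7) and a four-carbon unit (C8, C9, C10 and the quaternary C1; daucane numbering). One intramolecular (4+3) cycloaddition of a silyl-activated epoxy enol silane with a tethered (E,E)-diene forms C1–C5 and C7–C8, closing the cyclopentane and the cycloheptene together. It exploits the oxygen pattern O–C4–C5–C6–O spanning both rings: the epoxide oxygen becomes the C4 tertiary hydroxyl and the oxyallyl carbon becomes the C6 ketone. The precursor is an acyclic epoxy methyl ketone enol silane whose two-carbon tether carries the C2 silyloxy group.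

Key step: step 12

Remark on numbering: daucane numbering is used for the bicyclic compounds (C1 quaternary methyl-bearing ring-fusion carbon, C2 secondary carbinol, C3 CH2, C4 isopropyl-bearing tertiary carbinol, C5 ring-fusion CH, C6 ester carbinol, C7 CH2, C8 methyl-bearing alkene carbon, C9 alkene CH, C10 CH2), and the same labels are used for the corresponding carbons of the acyclic precursors.
Remark on supply: 4-(tert-butyldimethylsilyloxy)benzoic acid, allenylboronic acid pinacol ester and the phosphoric acid (S)-TRIP are taken as catalogue chemicals.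

Step 1
Reactants: 1 (E)-but-2-enal; 2 2-(triphenylphosphoranylidene)propanal
Product: 3 (2E,4E)-2-methylhexa-2,4-dienal
Conditions: toluene, 80 °C
Reagents that add atoms: 2-(triphenylphosphoranylidene)propanal, CC(C=O)=P(c1ccccc1)(c1ccccc1)c1ccccc1
Why: Wittig olefination with a stabilised formyl ylide is E-selective for the new trisubstituted alkene and leaves the existing E-alkene untouched, giving the diene carbons C8–C10 and C1 with the future C2 as aldehyde.

Step 2
Reactants: 3 (2E,4E)-2-methylhexa-2,4-dienal; 4 allenylboronic acid pinacol ester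
Product: 5 (4S,5E,7E)-5-methylnona-5,7-dien-1-yn-4-ol
Conditions: (S)-TRIP phosphoric acid (5 mol %), 4 Å MS, toluene, −20 °C; aqueous work-up
Reagents that add atoms: allenylboronic acid pinacol ester, C=C=CB1OC(C)(C)C(C)(C)O1
Why: Chiral-phosphoric-acid-catalysed propargylation of the aldehyde by the allenylboronate (closed six-membered SE2′ transition state) should deliver the propargyl group to the Si face and set the C2 carbinol as S, the catalyst antipode being the one chosen for this sense.

Step 3
Reactants: 5 (4S,5E,7E)-5-methylnona-5,7-dien-1-yn-4-ol; 6 tert-butyldimethylsilyl chloride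
Product: 7 tert-butyl(dimethyl){[(4S,5E,7E)-5-methylnona-5,7-dien-1-yn-4-yl]oxy}silane
Conditions: imidazole, DMF, rt
Reagents that add atoms: tert-butyldimethylsilyl chloride, CC(C)(C)[Si](C)(C)Cl
Why: Standard silylation of the secondary alcohol gives a robust ether that lasts to the final step and later serves as the steric control element next to the diene.

Step 4
Reactants: 7 the silyl ether of step 3; 8 methyl chloroformate
Product: 10 methyl (5S,6E,8E)-5-(tert-butyldimethylsilyloxy)-6-methyldeca-6,8-dien-2-ynoate, via lithium acetylide 9 (not isolated)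
Conditions: n-BuLi, THF, −78 °C; then ClCO2Me, −78 → 0 °C
Reagents that add atoms: methyl chloroformate, COC(=O)Cl
Why: Deprotonation of the terminal alkyne and C-acylation of the acetylide with a chloroformate is a routine ynoate synthesis, and 7 has no other acidic or electrophilic site.

Step 5
Reactants: 10 the ynoate; 11 isopropylmagnesium chloride
Product: 13 methyl (2E,5S,6E,8E)-5-(tert-butyldimethylsilyloxy)-6-methyl-3-(propan-2-yl)deca-2,6,8-trienoate, via alkenylcopper adduct 12 (not isolated)
Conditions: i-PrMgCl (2.2 equiv), CuI (1.1 equiv), THF, −78 °C; NH4Cl/MeOH quench at −78 °C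
Reagents that add atoms: isopropylmagnesium chloride, CC(C)[Mg]Cl
Why: syn-Carbocupration of the ynoate and protonation of the configurationally stable alkenylcopper at low temperature place isopropyl cis to hydrogen, so the ester is cis to the CH2 tether (2E), the geometry that later fixes the C4/C5 relationship.

Step 6
Reactants: 13 the (2E)-enoate
Product: 14 (2E,5S,6E,8E)-5-(tert-butyldimethylsilyloxy)-6-methyl-3-(propan-2-yl)deca-2,6,8-trien-1-ol
Conditions: i-Bu2AlH (2.5 equiv), CH2Cl2, −78 °C; Rochelle salt work-up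
Reagents that add atoms: none
Why: 1,2-Reduction of the enoate by the aluminium hydride gives the allylic alcohol without touching the alkene geometry, the diene or the silyl ether.

Step 7
Reactants: 14 the allylic alcohol; 15 tert-butyl hydroperoxide
Product: 16 [(2R,3R)-3-{(2S,3E,5E)-2-(tert-butyldimethylsilyloxy)-3-methylhepta-3,5-dien-1-yl}-3-(propan-2-yl)oxiran-2-yl]methanol
Conditions: Ti(OiPr)4 (10 mol %), D-(−)-diethyl tartrate (12 mol %), t-BuOOH, 4 Å MS, CH2Cl2, −20 °C
Reagents that add atoms: tert-butyl hydroperoxide, CC(C)(C)OO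
Why: Sharpless asymmetric epoxidation is directed by the allylic hydroxyl, so only the C4=C5 alkene reacts, and D-(−)-tartrate should deliver oxygen to the face that gives the (2R,3R)-epoxide (4R at the future tertiary carbinol) under reagent control.

Step 8
Reactants: 16 the epoxy alcohol
Product: 17 (2S,3R)-3-{(2S,3E,5E)-2-(tert-butyldimethylsilyloxy)-3-methylhepta-3,5-dien-1-yl}-3-(propan-2-yl)oxirane-2-carbaldehyde
Conditions: Dess–Martin periodinane, pyridine, CH2Cl2, 0 °C
Reagents that add atoms: none
Why: Buffered Dess–Martin oxidation converts the primary alcohol into the aldehyde under non-acidic conditions that keep the trisubstituted epoxide intact.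

Step 9
Reactants: 17 the epoxy aldehyde; 18 methylmagnesium bromide
Product: 19 1-[(2R,3R)-3-{(2S,3E,5E)-2-(tert-butyldimethylsilyloxy)-3-methylhepta-3,5-dien-1-yl}-3-(propan-2-yl)oxiran-2-yl]ethan-1-ol (both carbinol epimers)
Conditions: MeMgBr, THF, −78 °C
Reagents that add atoms: methylmagnesium bromide, C[Mg]Br
Why: Grignard addition to the aldehyde is faster than epoxide opening at −78 °C, and the new carbinol centre, formed without control, is removed in the next step.

Step 10
Reactants: 19 the secondary epoxy alcohol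
Product: 20 1-[(2S,3R)-3-{(2S,3E,5E)-2-(tert-butyldimethylsilyloxy)-3-methylhepta-3,5-dien-1-yl}-3-(propan-2-yl)oxiran-2-yl]ethan-1-one
Conditions: Dess–Martin periodinane, pyridine, CH2Cl2, 0 °C → rt
Reagents that add atoms: none
Why: Dess–Martin oxidation of the secondary alcohol gives the α,β-epoxy methyl ketone, whose oxiranyl α-carbon cannot epimerise by enolisation.

Step 11
Reactants: 20 the epoxy methyl ketone; 21 chlorotriethylsilane
Product: 23 triethyl({1-[(2S,3R)-3-{(2S,3E,5E)-2-(tert-butyldimethylsilyloxy)-3-methylhepta-3,5-dien-1-yl}-3-(propan-2-yl)oxiran-2-yl]ethenyl}oxy)silane, via lithium enolate 22 (not isolated)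
Conditions: LiN(SiMe3)2, Et3SiCl, THF, −78 °C (silyl chloride present during deprotonation)
Reagents that add atoms: chlorotriethylsilane, CC[Si](Cl)(CC)CC
Why: Kinetic enolisation can occur only at the methyl group (an oxiranyl enolate would be too strained), and O-silylation under basic conditions gives the epoxy enol silane without a Lewis acid that could open the epoxide prematurely.

Step 12
Reactants: 23 the epoxy enol silane
Product: 25 (1R,2S,4R,5R,8R)-2-(tert-butyldimethylsilyloxy)-4-hydroxydauc-9-en-6-one, via cycloadduct triethylsilyl ether 24 (not isolated)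
Conditions: Et3SiOTf (10 mol %), CH2Cl2, −78 °C; then HF·pyridine, pyridine, THF, 0 °C → rt
Reagents that add atoms: none
Why: Catalytic Et3SiOTf silylates the epoxide oxygen, the C5–O bond ionises with help of the enol silane (2-silyloxyallyl cation character at C5–C6–C7), the diene terminus C1 attacks C5 anti to the departing oxygen, the allyl cation left on C8–C10 is captured at C8 by the enol carbon C7, and silyl transfer from the carbonyl oxygen to the C4 alkoxide releases the catalyst. The closest known reaction type is the silyl-triflate-catalysed intramolecular (4+3) cycloaddition of epoxy enol silanes with tethered dienes and furans. The cyclopentane closes by opening of the epoxide at the carbon remote from the tether (5-endo with respect to the epoxide, allowed by the allylic activation of C5), and the cycloheptene closes by 7-(enolendo)-endo-trig union of the enol silane with the allyl cation. C4 keeps the epoxide configuration, C5 is inverted so that the E-derived epoxide gives the C4 oxygen cis to the C5–C6 bond, the quaternary C1 follows from attack on the diene face that keeps the C2 silyloxy group in the diene plane beside C10–H and away from the C1 methyl (no A(1,2) strain) in an extended arrangement that leads to the trans ring fusion, and C8 (set by the E terminal alkene) is erased in step 15. The step needs diene facial selectivity and (4+3) capture in preference to (3+2) capture, ionisation at the tertiary epoxide carbon or loss of the dienylic silyl ether; the E,E-diene with the tether in the outside position, the short tether, the catalytic amount of Lewis acid and −78 °C are expected to secure this.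

Step 13
Reactants: 25 the β-hydroxy ketone
Product: 26 (1R,2S,4R,5S,6S,8R)-2-(tert-butyldimethylsilyloxy)dauc-9-ene-4,6-diol
Conditions: Me4NBH(OAc)3, MeCN/AcOH, −30 °C
Reagents that add atoms: none
Why: In this hydroxyl-directed (Evans–Saksena type) reduction the C4 alkoxy(diacetoxy)borohydride should deliver hydride intramolecularly to the face of the C6 carbonyl on which the C4–O bond lies, giving the 4,6-anti diol, i.e. the 6S carbinol.

Step 14
Reactants: 26 the diol; 27 4-(tert-butyldimethylsilyloxy)benzoic acid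
Product: 28 (1R,2S,4R,5S,6S,8R)-2-(tert-butyldimethylsilyloxy)-4-hydroxydauc-9-en-6-yl 4-(tert-butyldimethylsilyloxy)benzoate
Conditions: DCC, DMAP, CH2Cl2, rt
Reagents that add atoms: 4-(tert-butyldimethylsilyloxy)benzoic acid, CC(C)(C)[Si](C)(C)Oc1ccc(cc1)C(=O)O
Why: Steglich esterification acylates the secondary C6 hydroxyl, the tertiary C4 hydroxyl being too hindered to compete, and the silyl-protected phenol cannot self-condense.

Step 15
Reactants: 28 the dauc-9-ene ester
Product: 29 (1R,2S,4R,5S,6S)-2-(tert-butyldimethylsilyloxy)-4-hydroxydauc-8-en-6-yl 4-(tert-butyldimethylsilyloxy)benzoate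
Conditions: RuHCl(CO)(PPh3)3 (10 mol %), toluene, 80 °C
Reagents that add atoms: none
Why: Ruthenium-hydride-catalysed alkene isomerisation (insertion/β-hydride elimination) should move the C9=C10 bond one position to the trisubstituted C8=C9 alkene, because C8–H is the only β-hydrogen that leads onward (C1 is quaternary) and further migration would require a tertiary alkylruthenium at C8.

Step 16
Reactants: 29 the dauc-8-ene ester
Product: 30 (1R,2S,4R,5S,6S)-2,4-dihydroxydauc-8-en-6-yl 4-hydroxybenzoate
Conditions: HF·pyridine, THF, 0 °C → rt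
Reagents that add atoms: none
Why: Fluoride-mediated desilylation removes the hindered secondary alkyl silyl ether and the aryl silyl ether under mildly acidic conditions that leave the benzoate, the tertiary alcohol and the alkene untouched.

Compound list
1 | (E)-but-2-enal (crotonaldehyde) | C/C=C/C=O | starting material
2 | 2-(triphenylphosphoranylidene)propanal | CC(C=O)=P(c1ccccc1)(c1ccccc1)c1ccccc1 | starting material
3 | (2E,4E)-2-methylhexa-2,4-dienal | O=C/C(C)=C/C=C/C | intermediate
4 | allenylboronic acid pinacol ester | C=C=CB1OC(C)(C)C(C)(C)O1 | starting material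
5 | (4S,5E,7E)-5-methylnona-5,7-dien-1-yn-4-ol | C#CC[C@H](O)/C(C)=C/C=C/C | intermediate
6 | tert-butyldimethylsilyl chloride | CC(C)(C)[Si](C)(C)Cl | starting material
7 | tert-butyl(dimethyl){[(4S,5E,7E)-5-methylnona-5,7-dien-1-yn-4-yl]oxy}silane | C#CC[C@H](O[Si](C)(C)C(C)(C)C)/C(C)=C/C=C/C | intermediate
8 | methyl chloroformate | COC(=O)Cl | starting material
9 | lithium acetylide of 7 | [Li]C#CC[C@H](O[Si](C)(C)C(C)(C)C)/C(C)=C/C=C/C | intermediate
10 | methyl (5S,6E,8E)-5-(tert-butyldimethylsilyloxy)-6-methyldeca-6,8-dien-2-ynoate | COC(=O)C#CC[C@H](O[Si](C)(C)C(C)(C)C)/C(C)=C/C=C/C | intermediate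
11 | isopropylmagnesium chloride | CC(C)[Mg]Cl | starting material
12 | alkenylcopper adduct of 10 (copper on C2 of the enoate, cis to isopropyl) | COC(=O)/C([Cu])=C(/C(C)C)C[C@H](O[Si](C)(C)C(C)(C)C)/C(C)=C/C=C/C | intermediate
13 | methyl (2E,5S,6E,8E)-5-(tert-butyldimethylsilyloxy)-6-methyl-3-(propan-2-yl)deca-2,6,8-trienoate | COC(=O)/C=C(/C(C)C)C[C@H](O[Si](C)(C)C(C)(C)C)/C(C)=C/C=C/C | intermediate
14 | (2E,5S,6E,8E)-5-(tert-butyldimethylsilyloxy)-6-methyl-3-(propan-2-yl)deca-2,6,8-trien-1-ol | OC/C=C(/C(C)C)C[C@H](O[Si](C)(C)C(C)(C)C)/C(C)=C/C=C/C | intermediate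
15 | tert-butyl hydroperoxide | CC(C)(C)OO | starting material
16 | [(2R,3R)-3-{(2S,3E,5E)-2-(tert-butyldimethylsilyloxy)-3-methylhepta-3,5-dien-1-yl}-3-(propan-2-yl)oxiran-2-yl]methanol | OC[C@H]1O[C@@]1(C(C)C)C[C@H](O[Si](C)(C)C(C)(C)C)/C(C)=C/C=C/C | intermediate
17 | (2S,3R)-3-{(2S,3E,5E)-2-(tert-butyldimethylsilyloxy)-3-methylhepta-3,5-dien-1-yl}-3-(propan-2-yl)oxirane-2-carbaldehyde | O=C[C@H]1O[C@@]1(C(C)C)C[C@H](O[Si](C)(C)C(C)(C)C)/C(C)=C/C=C/C | intermediate
18 | methylmagnesium bromide | C[Mg]Br | starting material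
19 | 1-[(2R,3R)-3-{(2S,3E,5E)-2-(tert-butyldimethylsilyloxy)-3-methylhepta-3,5-dien-1-yl}-3-(propan-2-yl)oxiran-2-yl]ethan-1-ol (both carbinol epimers) | CC(O)[C@H]1O[C@@]1(C(C)C)C[C@H](O[Si](C)(C)C(C)(C)C)/C(C)=C/C=C/C | intermediate
20 | 1-[(2S,3R)-3-{(2S,3E,5E)-2-(tert-butyldimethylsilyloxy)-3-methylhepta-3,5-dien-1-yl}-3-(propan-2-yl)oxiran-2-yl]ethan-1-one | CC(=O)[C@H]1O[C@@]1(C(C)C)C[C@H](O[Si](C)(C)C(C)(C)C)/C(C)=C/C=C/C | intermediate
21 | chlorotriethylsilane | CC[Si](Cl)(CC)CC | starting material
22 | lithium enolate of 20 (methyl-side enolate, epoxide unchanged) | [Li]OC(=C)[C@H]1O[C@@]1(C(C)C)C[C@H](O[Si](C)(C)C(C)(C)C)/C(C)=C/C=C/C | intermediate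
23 | triethyl({1-[(2S,3R)-3-{(2S,3E,5E)-2-(tert-butyldimethylsilyloxy)-3-methylhepta-3,5-dien-1-yl}-3-(propan-2-yl)oxiran-2-yl]ethenyl}oxy)silane | C=C(O[Si](CC)(CC)CC)[C@H]1O[C@@]1(C(C)C)C[C@H](O[Si](C)(C)C(C)(C)C)/C(C)=C/C=C/C | intermediate
24 | (1R,2S,4R,5R,8R)-2-(tert-butyldimethylsilyloxy)-4-(triethylsilyloxy)dauc-9-en-6-one (trans-fused) | C[C@H]1C=C[C@]2(C)[C@@H](C(=O)C1)[C@](O[Si](CC)(CC)CC)(C(C)C)C[C@@H]2O[Si](C)(C)C(C)(C)C | intermediate
25 | (1R,2S,4R,5R,8R)-2-(tert-butyldimethylsilyloxy)-4-hydroxydauc-9-en-6-one | C[C@H]1C=C[C@]2(C)[C@@H](C(=O)C1)[C@](O)(C(C)C)C[C@@H]2O[Si](C)(C)C(C)(C)C | intermediate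
26 | (1R,2S,4R,5S,6S,8R)-2-(tert-butyldimethylsilyloxy)dauc-9-ene-4,6-diol | C[C@H]1C=C[C@]2(C)[C@@H]([C@@H](O)C1)[C@](O)(C(C)C)C[C@@H]2O[Si](C)(C)C(C)(C)C | intermediate
27 | 4-(tert-butyldimethylsilyloxy)benzoic acid | CC(C)(C)[Si](C)(C)Oc1ccc(cc1)C(=O)O | starting material
28 | (1R,2S,4R,5S,6S,8R)-2-(tert-butyldimethylsilyloxy)-4-hydroxydauc-9-en-6-yl 4-(tert-butyldimethylsilyloxy)benzoate | C[C@H]1C=C[C@]2(C)[C@@H]([C@@H](OC(=O)c3ccc(O[Si](C)(C)C(C)(C)C)cc3)C1)[C@](O)(C(C)C)C[C@@H]2O[Si](C)(C)C(C)(C)C | intermediate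
29 | (1R,2S,4R,5S,6S)-2-(tert-butyldimethylsilyloxy)-4-hydroxydauc-8-en-6-yl 4-(tert-butyldimethylsilyloxy)benzoate | CC1=CC[C@]2(C)[C@@H]([C@@H](OC(=O)c3ccc(O[Si](C)(C)C(C)(C)C)cc3)C1)[C@](O)(C(C)C)C[C@@H]2O[Si](C)(C)C(C)(C)C | intermediate
30 | (1R,2S,4R,5S,6S)-2,4-dihydroxydauc-8-en-6-yl 4-hydroxybenzoate | CC1=CC[C@]2(C)[C@@H]([C@@H](OC(=O)c3ccc(O)cc3)C1)[C@](O)(C(C)C)C[C@@H]2O | target

Total step count: 16
Longest linear sequence: 16 steps (from 1 to 30)

Steps most likely to fail

Step 12 (key step). The tethered diene may attack the activated epoxide with poor facial selectivity, the silylated epoxide may ionise at its tertiary carbon and rearrange, or the dienylic silyl ether may ionise under the Lewis acid. The fallback generates the oxyallyl cation from an α-bromo ketone under basic conditions, without a Lewis acid. Setting out from 20, MgBr2·OEt2 (Et2O, −20 °C) should open the epoxide at the carbon next to the carbonyl group with inversion to give the bromohydrin (3R,4R,6S,7E,9E)-3-bromo-6-(tert-butyldimethylsilyloxy)-4-hydroxy-7-methyl-4-(propan-2-yl)undeca-7,9-dien-2-one F1. Et3SiOTf and 2,6-lutidine (CH2Cl2, −78 °C) then silylate the tertiary hydroxyl to give (3R,4R,6S,7E,9E)-3-bromo-6-(tert-butyldimethylsilyloxy)-7-methyl-4-(propan-2-yl)-4-(triethylsilyloxy)undeca-7,9-dien-2-one F2. NaOCH2CF3 in CF3CH2OH (0 °C) forms the methyl-side enolate, which loses bromide to give the free 2-oxyallyl cation; this should undergo the same intramolecular (4+3) cycloaddition through the extended arrangement, and the route is rejoined at 24.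

Step 15. The hindered cis alkene may not insert into the metal hydride (the ruthenium must approach the face that carries C8–H, which is also the face of the angular methyl), or migration may run on to the C7=C8 isomer. The fallback places the alkene by a regiospecific redox sequence at the ketone stage. Setting out from 25, LiN(i-Pr)2 and Me3SiCl (THF, −78 °C) give the bis(trimethylsilyl) derivative 2-(tert-butyldimethylsilyloxy)-4,6-bis(trimethylsilyloxy)dauca-6,9-diene (configuration of 25 at C1, C2, C4, C5 and C8) F3. Saegusa–Ito dehydrogenation with Pd(OAc)2 in MeCN and a citric acid work-up give the linear dienone (1R,2S,4R,5R)-2-(tert-butyldimethylsilyloxy)-4-hydroxydauca-7,9-dien-6-one F4. Lithium in NH3/THF at −78 °C with a solid NH4Cl quench (dissolving-metal 1,6-reduction, kinetic α-protonation of the dienolate) should give the β,γ-unsaturated ketone (1R,2S,4R,5R)-2-(tert-butyldimethylsilyloxy)-4-hydroxydauc-8-en-6-one F5. Me4NBH(OAc)3 as in step 13 gives (1R,2S,4R,5S,6S)-2-(tert-butyldimethylsilyloxy)dauc-8-ene-4,6-diol F6, and DCC/DMAP esterification with 27 rejoins the route at 29.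

Step 13. Internal hydride delivery from the hindered tertiary alkoxyborohydride may be slow, so that external attack from the other face gives the C6 epimer. The fallback reverses the sense of reduction on purpose and installs the ester with inversion. Setting out from 25, LiBH(s-Bu)3 (THF, −78 °C) should attack C6 from the face opposite the angular C1 methyl to give the 6-epimeric diol (1R,2S,4R,5S,6R,8R)-2-(tert-butyldimethylsilyloxy)dauc-9-ene-4,6-diol F7. Mitsunobu esterification with 27 (PPh3, DIAD, toluene, 0 °C → rt) inverts C6 and rejoins the route at 28.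

Further compounds
F1 | step 12 | (3R,4R,6S,7E,9E)-3-bromo-6-(tert-butyldimethylsilyloxy)-4-hydroxy-7-methyl-4-(propan-2-yl)undeca-7,9-dien-2-one | CC(=O)[C@H](Br)[C@](O)(C(C)C)C[C@H](O[Si](C)(C)C(C)(C)C)/C(C)=C/C=C/C
F2 | step 12 | (3R,4R,6S,7E,9E)-3-bromo-6-(tert-butyldimethylsilyloxy)-7-methyl-4-(propan-2-yl)-4-(triethylsilyloxy)undeca-7,9-dien-2-one | CC(=O)[C@H](Br)[C@](O[Si](CC)(CC)CC)(C(C)C)C[C@H](O[Si](C)(C)C(C)(C)C)/C(C)=C/C=C/C
F3 | step 15 | 2-(tert-butyldimethylsilyloxy)-4,6-bis(trimethylsilyloxy)dauca-6,9-diene (configuration of 25 at C1, C2, C4, C5 and C8) | C[C@H]1C=C[C@]2(C)[C@@H](C(O[Si](C)(C)C)=C1)[C@](O[Si](C)(C)C)(C(C)C)C[C@@H]2O[Si](C)(C)C(C)(C)C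
F4 | step 15 | (1R,2S,4R,5R)-2-(tert-butyldimethylsilyloxy)-4-hydroxydauca-7,9-dien-6-one | CC1C=C[C@]2(C)[C@@H](C(=O)C=1)[C@](O)(C(C)C)C[C@@H]2O[Si](C)(C)C(C)(C)C
F5 | step 15 | (1R,2S,4R,5R)-2-(tert-butyldimethylsilyloxy)-4-hydroxydauc-8-en-6-one | CC1=CC[C@]2(C)[C@@H](C(=O)C1)[C@](O)(C(C)C)C[C@@H]2O[Si](C)(C)C(C)(C)C
F6 | step 15 | (1R,2S,4R,5S,6S)-2-(tert-butyldimethylsilyloxy)dauc-8-ene-4,6-diol | CC1=CC[C@]2(C)[C@@H]([C@@H](O)C1)[C@](O)(C(C)C)C[C@@H]2O[Si](C)(C)C(C)(C)C
F7 | step 13 | (1R,2S,4R,5S,6R,8R)-2-(tert-butyldimethylsilyloxy)dauc-9-ene-4,6-diol | C[C@H]1C=C[C@]2(C)[C@@H]([C@H](O)C1)[C@](O)(C(C)C)C[C@@H]2O[Si](C)(C)C(C)(C)C
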